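Remark on the structure: atoms are numbered as in the isochromene ring (C1, O2, C3, C4, C4a, C5, C6, C7, C8, C8a; O7 is the oxygen on C7). Ring A is the carbocycle (C4a to C8a) and ring B is the pyran. The SMILES is read as 7R (CIP order O7 > C8 > C6 > CH3).

## The problem

- Compound 18 is a 6H-isochromene-6,8(7H)-dione. Ring A (C4a, C5, C6, C7, C8, C8a) is cross-conjugated with pyran ring B (C1, O2, C3, C4, C4a, C8a), and every ring atom except C7 is sp2.
- C7 is the only stereocentre. It is quaternary, carries CH3 and the octanoyloxy group, and sits between the C6 and C8 ketones. No other stereocentre exists to control it.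
- C7 is stereogenic only because C8a carries C1 while C5 carries hydrogen. A ring A that lacks C1 is converted into its mirror image by a hydrogen shift through a mirror-symmetric dienol. C1 must therefore be on C8a whenever ring A exists.
- The 2-acyloxy-1,3-dione is cleaved by alkoxides (retro-Claisen) and the ester can migrate under base. C1 of ring B is attacked by amines. The end game has to be neutral or acidic.
- The enabling feature has two parts. First, O7–C7(CH3)–C6 is the skeleton of lactic acid. Second, every ring-closing bond away from C7 (C4a–C8a in ring A, O2–C1 and O2–C3 in ring B) lies β or δ to the C8 or C6 carbonyl, so each can be made by conjugate addition to an alkyne. The bicycle is then the folded form of an unbranched C16 chain.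

## Retrosynthesis

**18 to 15 (key step).** The cuts are C4a–C8a of ring A and O2–C3 of ring B, and O2–C1 is exchanged for N–C1. Cutting C7–O7 (the arene route) or C7–C8 would leave C7 to be made on or next to a flat ring. This cut leaves all four bonds of C7 intact. Precursor 15 is an open C16 chain with no ring, an enaminone at one end and a diynone at the other, and its only stereocentre is that of 18. The forward reaction needs C8a to add to C4a (not oxygen, not C3), then hydrolysis at C1 and closure of O2 onto C3.

**15 to 14.** The cut is the ester bond at O7. Acylation is placed before cyclisation because the free hydroxyl of 14 sits 5-endo to the ynone and would compete in the cascade. The forward reaction must acylate a hindered tertiary alkoxide without touching the enaminone or the diynone.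

**14 to 8 and 12.** The cut is C5–C6. C6 is the carboxyl carbon of lactic acid, kept as the lactone carbonyl of 8. Acetylide 13, made from 12, converts it into the ynone, and collapse of the acetal frees O7. The diyne cannot be attached earlier, because the lactone is needed for the enolate step that sets C7 and an ynone would not survive that step. The acetylide must add once, and to the lactone rather than the vinylogous amide.

**8 to 7, 6, and then 3 and 4.** The cuts are C1=C8a (C1 is condensed onto methyl ketone 7 as an aminomethylene unit) and C7–C8 (aldol of enolate 5 with 4, then oxidation of 6). This is the stereo-defining cut: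

- In 3 the configuration of lactic acid is copied into the acetal carbon.
- The acetal carbon then directs 4 to the face anti to tert-butyl, so C8 replaces the hydrogen of lactic acid with retention.
- (R)-Lactic acid therefore maps onto 7R. The descriptor reads S in 6, 7, 8, 14 and 15 only because the CIP order changes.

The enaminone is the chosen form of C8–C8a–C1 because it has no acidic hydrogen, resists acetylide, is nucleophilic at C8a and carries C1 from the start.

**3 to 1 and 2; 12 to 9 and 10.** The acetal C–O bonds are cut back to the hydroxy acid 1 and aldehyde 2. The C3–heptyl bond of the diyne is cut back to dichloride 9 and bromide 10 through diacetylide 11. Both are one-step preparations of known type from commercial materials.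

## Roads not taken

**Alternative 1:** the obvious route. The cuts are C7–O7 and O2–C3.
- Forward: alkynylbenzaldehyde A1, made by Sonogashira coupling, would be cycloisomerised with Au(OAc)3 to 2-benzopyrylium salt A2. A2 would be oxidised at C7 with a chiral oxidant and O-acylated to 18.
- It is about three steps shorter.
- It creates C7 on a planar ring whose two faces differ only through the distant C1 and C5 environments. All stereocontrol then rests on one reagent-controlled oxidation with a stoichiometric chiral oxidant, and the quinol products are prone to over-oxidation and dimerisation.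
- The chosen plan takes C7 from the chiral pool with a predictable sense and never has to create asymmetry on a flat ring.

**Alternative 2:** carbene-catalysed crossed benzoin closure of ring A. The cut is C7–C8.
- Forward: a chiral triazolium carbene would add to the C8 aldehyde of pyranylidene diketo aldehyde A3, and the acyl anion equivalent would attack the C7 ketone, closing ring A and setting C7 catalytically.
- A3 is no simpler than 18. Its exocyclic C4a=C5 bond would have to be built on a 4-pyranone carbonyl, where nucleophiles prefer C1.
- Its aldehyde is a vinylogous formate and poorly electrophilic, and the adjacent C6 ketone offers a competing five-membered closure.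

**Alternative 3:** dearomative C-methylation. The cut is C7–CH3.
- Forward: the vinylogous acid A4 would be methylated at C7 under chiral phase-transfer conditions.
- The anion is ambident. Methylation at O6, O8 or C5 competes with a C7 that is deactivated by its acyloxy group, and the ester would migrate among three oxygens under base.
- There is no reliable enantioselective methylation of this enolate type, and A4 needs the same arene and alkyne chemistry as Alternative 1, so nothing is saved.

Key step: step 8

## Route

Step 1
Reactants: 1 (R)-lactic acid; 2 pivalaldehyde
Product: 3 (2R,5R)-2-tert-butyl-5-methyl-1,3-dioxolan-4-one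
Conditions: p-TsOH·H2O (cat.), H2SO4 (cat.), pentane, reflux, Dean–Stark; crystallisation from pentane at −78 °C
Reagents that add atoms: none
Why: Acid-catalysed acetalisation of an α-hydroxy acid with azeotropic removal of water. The cis acetal (tert-butyl and methyl on the same face) should predominate and be purified by cold crystallisation, so the acetal centre (2R) is set by C5 of the lactic acid.

Step 2
Reactants: 3 (2R,5R)-2-tert-butyl-5-methyl-1,3-dioxolan-4-one; 4 acetaldehyde
Product: 6 (2R,5S)-2-tert-butyl-5-(1-hydroxyethyl)-5-methyl-1,3-dioxolan-4-one (both carbinol epimers), via lithium enolate 5 (not isolated)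
Conditions: LiN(i-Pr)2, THF, −78 °C; then 4, −78 °C; aq. NH4Cl
Reagents that add atoms: none
Why: Aldol addition of a chiral lactone enolate (self-regeneration of stereocentres). Enolisation erases C5, but the tert-butyl group on the 2R acetal carbon blocks one face, so 4 should add anti to it and C8 takes the place of the lactic acid hydrogen with retention, fixing C7 of 18. Both carbinol epimers are used because that centre is oxidised next.

Step 3
Reactants: 6 (2R,5S)-2-tert-butyl-5-(1-hydroxyethyl)-5-methyl-1,3-dioxolan-4-one
Product: 7 (2R,5S)-5-acetyl-2-tert-butyl-5-methyl-1,3-dioxolan-4-one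
Conditions: Dess–Martin periodinane, NaHCO3, CH2Cl2, 0 to 23 °C
Reagents that add atoms: none
Why: Dess–Martin oxidation of a secondary alcohol under buffered conditions. The product has no hydrogen between its two carbonyls, so the quaternary centre cannot epimerise.

Step 4
Reactants: 7 (2R,5S)-5-acetyl-2-tert-butyl-5-methyl-1,3-dioxolan-4-one
Product: 8 (2R,5S)-2-tert-butyl-5-[(2E)-3-(dimethylamino)prop-2-enoyl]-5-methyl-1,3-dioxolan-4-one
Conditions: Me2NCH(OMe)2 (3 equiv), toluene, 80 °C
Reagents that add atoms: N,N-dimethylformamide dimethyl acetal, COC(OC)N(C)C
Why: Condensation of a methyl ketone with an amide acetal to the (E)-enaminone. The methyl group is the only enolisable position, so C1 can only end up on C8a. The resulting vinylogous amide has no acidic hydrogen and a poorly electrophilic carbonyl, as step 6 requires.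

Step 5
Reactants: 9 1,4-dichlorobut-2-yne; 10 1-bromoheptane
Product: 12 undeca-1,3-diyne, via sodium buta-1,3-diyn-1-ide 11 (not isolated)
Conditions: NaNH2 (3 equiv), liquid NH3, −33 °C; then 10, THF, −33 to 23 °C
Reagents that add atoms: none
Why: Twofold dehydrochlorination gives buta-1,3-diyne, whose monosodium salt 11 is alkylated by the primary bromide (acetylide alkylation). Three equivalents of NaNH2 limit dialkylation; the diyne is used at once as a solution.

Step 6
Reactants: 12 undeca-1,3-diyne; 8 (2R,5S)-2-tert-butyl-5-[(2E)-3-(dimethylamino)prop-2-enoyl]-5-methyl-1,3-dioxolan-4-one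
Product: 14 (1E,4S)-1-(dimethylamino)-4-hydroxy-4-methylhexadec-1-ene-6,8-diyne-3,5-dione, via lithium undeca-1,3-diyn-1-ide 13 (not isolated)
Conditions: 12, n-BuLi, THF, −78 °C; then 8, −78 °C; AcOH, −78 to 0 °C
Reagents that add atoms: none
Why: Addition of a lithium acetylide to a lactone carbonyl to give an ynone. The tetrahedral adduct should persist at −78 °C, which prevents a second addition, and on acidic quench it collapses with loss of the acetal as pivalaldehyde, freeing O7. The enaminone carbonyl is deactivated by nitrogen, 8 has no acidic hydrogen, and C7 is not touched.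

Step 7
Reactants: 14 (1E,4S)-1-(dimethylamino)-4-hydroxy-4-methylhexadec-1-ene-6,8-diyne-3,5-dione
Product: 15 (1E,4S)-1-(dimethylamino)-4-methyl-3,5-dioxohexadec-1-ene-6,8-diyn-4-yl octanoate
Conditions: LiN(SiMe3)2 (1.0 equiv), THF, −78 °C; then octanoyl chloride, −78 to −40 °C
Reagents that add atoms: octanoyl chloride, CCCCCCCC(=O)Cl
Why: O-acylation of a lithium tertiary alkoxide with an acid chloride. The hydroxyl is the only acidic hydrogen of 14, the enaminone carbon should not react with an acid chloride at this temperature, and the alkoxide is trapped cold before it can add to the ynone.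

Step 8
Reactants: 15 (1E,4S)-1-(dimethylamino)-4-methyl-3,5-dioxohexadec-1-ene-6,8-diyn-4-yl octanoate
Product: 18 (7R)-3-heptyl-7-methyl-6,8-dioxo-7,8-dihydro-6H-isochromen-7-yl octanoate, via cyclic enaminone 16 (not isolated), via hydroxymethylidene dione 17 (not isolated)
Conditions: toluene/AcOH (5:1), 50 °C; then H2O, Au(OAc)3 (5 mol %), 40 °C
Reagents that add atoms: water, O
Why: Proposed new method: an intramolecular version of the first stage of the Bohlmann–Rahtz reaction (conjugate addition of an enamine carbon to an ynone) is coupled to the oxa-cyclisation known for alkynyl formyl enols of this ring system. C8a, the nucleophilic α-carbon of the enaminone, adds to C4a, the β-carbon of the acid-activated diynone (6-endo-dig, ring A), and proton transfer from C8a to C5 gives the push–pull enaminone 16. Added water then hydrolyses the vinylogous amide at C1 to enol 17, whose oxygen adds to C3, the δ-terminus of the enynone, under catalysis by trivalent gold (6-endo-dig, ring B). No stereocentre is formed: C7 is quaternary, lies outside every bond that is made, and because C1 is on C8a from the start the ring never passes through the mirror-symmetric dienol that would racemise it. The step needs carbon rather than oxygen attack of the enaminone (expected for a soft acceptor, and it leads to the more stabilised vinylogous amide), attack at C4a rather than C3 (only C4a gives a six-membered ring), and 6-endo rather than 5-exo oxygen attack (C3 is the conjugate position of the C6 carbonyl). The acidic medium keeps the released dimethylamine protonated so that it cannot reopen ring B.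

## Compound list

1 | (R)-lactic acid, (2R)-2-hydroxypropanoic acid | C[C@@H](O)C(=O)O | starting material
2 | pivalaldehyde (2,2-dimethylpropanal) | CC(C)(C)C=O | starting material
3 | (2R,5R)-2-tert-butyl-5-methyl-1,3-dioxolan-4-one | C[C@H]1O[C@@H](C(C)(C)C)OC1=O | intermediate
4 | acetaldehyde | CC=O | starting material
5 | lithium (2R)-2-tert-butyl-5-methyl-1,3-dioxol-4-olate (lithium enolate of 3) | CC1=C([O-])O[C@H](C(C)(C)C)O1.[Li+] | intermediate
6 | (2R,5S)-2-tert-butyl-5-(1-hydroxyethyl)-5-methyl-1,3-dioxolan-4-one (both carbinol epimers) | C[C@@]1(C(C)O)O[C@@H](C(C)(C)C)OC1=O | intermediate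
7 | (2R,5S)-5-acetyl-2-tert-butyl-5-methyl-1,3-dioxolan-4-one | C[C@@]1(C(C)=O)O[C@@H](C(C)(C)C)OC1=O | intermediate
8 | (2R,5S)-2-tert-butyl-5-[(2E)-3-(dimethylamino)prop-2-enoyl]-5-methyl-1,3-dioxolan-4-one | C[C@@]1(C(=O)/C=C/N(C)C)O[C@@H](C(C)(C)C)OC1=O | intermediate
9 | 1,4-dichlorobut-2-yne | ClCC#CCCl | starting material
10 | 1-bromoheptane | CCCCCCCBr | starting material
11 | sodium buta-1,3-diyn-1-ide | [Na+].[C-]#CC#C | intermediate
12 | undeca-1,3-diyne | C#CC#CCCCCCCC | intermediate
13 | lithium undeca-1,3-diyn-1-ide | [Li+].[C-]#CC#CCCCCCCC | intermediate
14 | (1E,4S)-1-(dimethylamino)-4-hydroxy-4-methylhexadec-1-ene-6,8-diyne-3,5-dione | CCCCCCCC#CC#CC(=O)[C@@](C)(O)C(=O)/C=C/N(C)C | intermediate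
15 | (1E,4S)-1-(dimethylamino)-4-methyl-3,5-dioxohexadec-1-ene-6,8-diyn-4-yl octanoate | CCCCCCCC#CC#CC(=O)[C@@](C)(OC(=O)CCCCCCC)C(=O)/C=C/N(C)C | intermediate
16 | (1R,3E)-3-[(dimethylamino)methylidene]-1-methyl-4-(non-1-yn-1-yl)-2,6-dioxocyclohex-4-en-1-yl octanoate | CN(C)/C=C1\C(C#CCCCCCCC)=CC(=O)[C@@](C)(OC(=O)CCCCCCC)C1=O | intermediate
17 | (1R,3E)-3-(hydroxymethylidene)-1-methyl-4-(non-1-yn-1-yl)-2,6-dioxocyclohex-4-en-1-yl octanoate | O/C=C1\C(C#CCCCCCCC)=CC(=O)[C@@](C)(OC(=O)CCCCCCC)C1=O | intermediate
18 | (7R)-3-heptyl-7-methyl-6,8-dioxo-7,8-dihydro-6H-isochromen-7-yl octanoate | CCCCCCCC(=O)O[C@]1(C)C(=O)C=C2C=C(CCCCCCC)OC=C2C1=O | target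

## Step count and risks

Total steps: 8. Longest linear sequence: 7 (steps 1, 2, 3, 4, 6, 7, 8); step 5 is the side branch to the diyne.

**Step 8 (key step, proposed new method).**
- Most likely failure: ambident attack, in which the enaminone oxygen rather than C8a adds to C4a, because both closures are six-membered. Hydrolysis of the open-chain enaminone followed by loss of the formyl carbon could also outrun carbocyclisation.
- Fallback with known reaction types: it sets out from 15. The enaminone would be hydrolysed first on wet silica with aqueous oxalic acid at 0 °C to formyl ketone enol F1. Ring A would then be closed as a base-catalysed intramolecular Michael addition of a 1,3-dicarbonyl anion to an ynone (Cs2CO3 cat., MeCN, 0 °C). This comes back to the route at 17, which is cyclised with Au(OAc)3 to 18.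

**Step 6.**
- Most likely failure: collapse of the tetrahedral adduct before the quench, which would allow a second acetylide addition to the new ynone, or addition of the freed tertiary alkoxide to the ynone in a 5-endo closure.
- Fallback: it sets out from 8. The lactone would be opened with MeNH(OMe)·HCl and i-PrMgCl in THF at −20 °C, with loss of pivalaldehyde, to hydroxy Weinreb amide F2. Two equivalents of 13 would then give a chelated adduct that releases the ketone only on work-up. This comes back to the route at 14.

**Step 7.**
- Most likely failure: 5-endo addition of the lithium alkoxide to the ynone before acylation, or acyl transfer to the enaminone carbon on warming.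
- Fallback: it sets out from 14 and moves the acylation to the end. Silylation with triethylsilyl triflate and 2,6-lutidine at −78 °C would give silyl ether F3. The conditions of step 8 would give silyl-protected bicycle F4. HF·pyridine would give tertiary alcohol F5, which would be acylated with octanoyl chloride and DMAP. This comes back to the route at 18.

**Step 4.**
- Most likely failure: ring opening of the acylal lactone, or retro-Claisen cleavage of the non-enolisable β-keto lactone, by the methanol and methoxide that the amide acetal releases at 80 °C.
- Fallback: it sets out from 3 and brings in C8, C8a and C1 as one three-carbon unit. Enolate 5 would be added to 3-(trimethylsilyl)prop-2-ynal to give propargylic alcohol F6. Dess–Martin oxidation would give silyl ynone F7. Dimethylamine in THF/MeOH at 0 °C would effect desilylation and conjugate addition. This comes back to the route at 8.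

## Further compounds

F1 | step 8 | (1Z,4S)-1-hydroxy-4-methyl-3,5-dioxohexadec-1-ene-6,8-diyn-4-yl octanoate | CCCCCCCC#CC#CC(=O)[C@@](C)(OC(=O)CCCCCCC)C(=O)/C=C\O
F2 | step 6 | (2S,4E)-5-(dimethylamino)-2-hydroxy-N-methoxy-N,2-dimethyl-3-oxopent-4-enamide | CON(C)C(=O)[C@@](C)(O)C(=O)/C=C/N(C)C
F3 | step 7 | (1E,4S)-1-(dimethylamino)-4-methyl-4-[(triethylsilyl)oxy]hexadec-1-ene-6,8-diyne-3,5-dione | CCCCCCCC#CC#CC(=O)[C@@](C)(O[Si](CC)(CC)CC)C(=O)/C=C/N(C)C
F4 | step 7 | (7R)-3-heptyl-7-methyl-7-[(triethylsilyl)oxy]-6H-isochromene-6,8(7H)-dione | CCCCCCCC1=CC2=CC(=O)[C@@](C)(O[Si](CC)(CC)CC)C(=O)C2=CO1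
F5 | step 7 | (7R)-3-heptyl-7-hydroxy-7-methyl-6H-isochromene-6,8(7H)-dione | CCCCCCCC1=CC2=CC(=O)[C@@](C)(O)C(=O)C2=CO1
F6 | step 4 | (2R,5S)-2-tert-butyl-5-[1-hydroxy-3-(trimethylsilyl)prop-2-yn-1-yl]-5-methyl-1,3-dioxolan-4-one (both carbinol epimers) | C[C@@]1(C(O)C#C[Si](C)(C)C)O[C@@H](C(C)(C)C)OC1=O
F7 | step 4 | (2R,5S)-2-tert-butyl-5-methyl-5-[3-(trimethylsilyl)prop-2-ynoyl]-1,3-dioxolan-4-one | C[C@@]1(C(=O)C#C[Si](C)(C)C)O[C@@H](C(C)(C)C)OC1=O
A1 | alternative 1 | 2,4-dihydroxy-3-methyl-6-(non-1-yn-1-yl)benzaldehyde | CCCCCCCC#Cc1cc(O)c(C)c(O)c1C=O
A2 | alternative 1 | 3-heptyl-6,8-dihydroxy-7-methylisochromenylium trifluoroacetate | CCCCCCCc1cc2cc(O)c(C)c(O)c2c[o+]1.[O-]C(=O)C(F)(F)F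
A3 | alternative 2 | (4Z)-4-(2,3-dioxobutylidene)-6-heptyl-4H-pyran-3-carbaldehyde | CCCCCCCC1=C/C(=C/C(=O)C(C)=O)C(C=O)=CO1
A4 | alternative 3 | 3-heptyl-6-hydroxy-8-oxo-8H-isochromen-7-yl octanoate | CCCCCCCC(=O)OC1=C(O)C=C2C=C(CCCCCCC)OC=C2C1=O
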